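Ring A is disconnected across C2–C3 and C5–C10, exploiting its two 1,3-relationships: C3/C5 through quaternary C4 become the nitronate and enamine carbons of an achiral γ-nitro ketone, and C2/C10 through C1 become the δ- and β-carbons of a dienyl β-keto ester bearing a chiral ester at C9. One amine-mediated domino operation (1,6-nitro-Michael, intramolecular Michael, aldol condensation) forms C2–C3, C5–C10 and C7–C8 and so closes rings A and B from two acyclic precursors. The 4α-ester is later carved from the gem-dimethyl group by a 6α-hydroxyl-directed hypoiodite reaction; the side chain follows by radical allylation and nickel/chromium coupling.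

Key step: step 6

Numbering: labdane-type numbering is used throughout (decalin C1–C10; C17 on C8; C18 = 4α carbon, C19 = 4β methyl; C20 on C10; chain C11–C16); "8-phenylmenthyl" means all-equatorial 5-methyl-2-(2-phenylpropan-2-yl)cyclohexyl.
Assumption: the route is written for whichever enantiomer of the 8-phenylmenthyl ester shields the face of the alkylidene keto ester that leaves the required C10 configuration open to attack.

Step 1
Reactants: 1 nitromethane; 2 mesityl oxide (4-methylpent-3-en-2-one)
Product: 3 4,4-dimethyl-5-nitropentan-2-one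
Conditions: DBU (cat.), MeCN, 23 °C
Reagents that add atoms: none
Why: Base-catalysed nitro-Michael addition to the β,β-disubstituted enone should give the γ-nitro ketone with the quaternary C4 and no stereocenter.

Step 2
Reactants: 4 8-phenylmenthol (enantiomer giving the required C10 configuration); 5 2,2,6-trimethyl-4H-1,3-dioxin-4-one
Product: 6 8-phenylmenthyl 3-oxobutanoate
Conditions: xylene, 140 °C
Reagents that add atoms: none
Why: Thermal cycloreversion of the dioxinone releases acetylketene, which acylates the hindered secondary alcohol (acetoacetylation).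

Step 3
Reactants: 6 8-phenylmenthyl 3-oxobutanoate
Product: 7 8-phenylmenthyl 2-acetyl-3-oxobutanoate
Conditions: AcCl, MgCl2, pyridine, CH2Cl2, 0 to 23 °C
Reagents that add atoms: acetyl chloride CC(=O)Cl
Why: Magnesium-mediated soft enolisation and C-acylation of the β-keto ester should give the tricarbonyl compound.

Step 4
Reactants: 7 8-phenylmenthyl 2-acetyl-3-oxobutanoate
Product: 8 8-phenylmenthyl 2-acetyl-3-(trifluoromethylsulfonyloxy)but-2-enoate
Conditions: Tf2O, Et3N, CH2Cl2, −78 °C
Reagents that add atoms: trifluoromethanesulfonic anhydride O=S(=O)(OS(=O)(=O)C(F)(F)F)C(F)(F)F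
Why: O-sulfonylation of the enolised tricarbonyl compound gives the vinyl triflate, and the two acetyl groups are equivalent so no regiochemical question arises.

Step 5
Reactants: 8 8-phenylmenthyl 2-acetyl-3-(trifluoromethylsulfonyloxy)but-2-enoate
Product: 9 8-phenylmenthyl 2-acetyl-3-methylpenta-2,4-dienoate
Conditions: tributyl(vinyl)stannane, Pd(PPh3)4 (cat.), LiCl, THF, 60 °C
Reagents that add atoms: tributyl(vinyl)stannane C=C[Sn](CCCC)(CCCC)CCCC
Why: Stille coupling of the vinyl triflate under zerovalent palladium catalysis installs the vinyl group that becomes C1=C2.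

Step 6
Reactants: 3 4,4-dimethyl-5-nitropentan-2-one; 9 8-phenylmenthyl 2-acetyl-3-methylpenta-2,4-dienoate
Product: 12 8-phenylmenthyl 4,4,8,10β-tetramethyl-3-nitro-6-oxo-trans-decal-7-ene-9β-carboxylate (5α-H, 9α-H, C3 epimers), via acyclic nitro diketo ester 10 (not isolated), via monocyclic Michael adduct 11 (not isolated)
Conditions: DBU (0.2 equiv), MeCN, 0 to 23 °C; then pyrrolidine, AcOH, 4 Å molecular sieves, 60 °C (one pot)
Reagents that add atoms: none
Why: DBU converts 3 into its nitronate, which adds in 1,6-fashion to the unhindered vinyl terminus C2 of 9 (C2–C3), proton transfer regenerates the alkylidene β-keto ester, the pyrrolidine enamine of the C6 ketone then attacks C10 through C5 (C5–C10), and a second enamine at C7 condenses with the C8 acetyl carbonyl and loses water. The closest known reaction type is the amine-mediated Michael/Michael/aldol-condensation domino sequence (nitro-Michael addition, enamine addition to an alkylidene 1,3-dicarbonyl compound, Robinson-type cyclodehydration). Ring A closes by a 6-exo-trig Michael addition and ring B by a 6-(enolendo)-exo-trig aldol addition followed by dehydration. C10 is set in the Michael step by the 8-phenylmenthyl ester, whose phenyl group covers one face of the acceptor so that the tethered enamine attacks the other; C5 (α to the C6 ketone) and C9 (α to the ester, γ to the enone) stay epimerisable and should settle as the trans-decalin with the C9 ester equatorial, while the C3 nitro centre is irrelevant because it is removed. The step needs the pairing C3 with C2 and C5 with C10: only the nitronate is nucleophilic in the first stage and it can reach only the vinyl terminus because C10 is fully substituted, and only attack through C5 gives a six-membered ring. It also needs the C7-to-C8 sense of aldol closure, which the C6 carbonyl secures by being flanked by C5 with its two quaternary neighbours, so that it serves as the enamine partner and not as the acceptor.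

Step 7
Reactants: 12 bicyclic nitro enone ester
Product: 14 8-phenylmenthyl 8α-hydroxy-4,4,8β,10β-tetramethyl-3-nitro-6-oxo-trans-decalin-9β-carboxylate, via C8 pinacol boronate 13 (not isolated)
Conditions: CuCl (cat.), Xantphos (cat.), NaOtBu, B2pin2, MeOH, THF, 23 °C; then NaBO3·4H2O, THF/H2O
Reagents that add atoms: bis(pinacolato)diboron CC1(C)OB(OC1(C)C)B1OC(C)(C)C(C)(C)O1 (boron of 13); sodium perborate [Na+].[O-]OB=O
Why: Copper-catalysed conjugate borylation and oxidation with retention should deliver the hydroxyl to C8 from the α face, away from the axial C10 methyl and the C9 ester, setting 8α-OH/8β-CH3.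

Step 8
Reactants: 14 nitro hydroxy ketone ester
Product: 15 8-phenylmenthyl 8α-hydroxy-4,4,8β,10β-tetramethyl-6-oxo-trans-decalin-9β-carboxylate
Conditions: Bu3SnH, AIBN, PhMe, 110 °C
Reagents that add atoms: none
Why: Radical denitration with tributyltin hydride replaces the secondary nitro group at C3 by hydrogen.

Step 9
Reactants: 15 hydroxy ketone ester
Product: 16 drimane-6α,8α,11-triol (4,4,8β,10β-tetramethyl-trans-decalin-6α,8α-diol with CH2OH at C9β)
Conditions: SmI2, H2O, Et3N, THF, 23 °C
Reagents that add atoms: none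
Why: Electron-transfer reduction should give the equatorial 6α-alcohol under thermodynamic control (the axial 6β position is blocked by C19 and C20) and reduce the ester to the C11 alcohol with release of the auxiliary.

Step 10
Reactants: 16 drimane-6α,8α,11-triol
Product: 17 8α,11-cyclic carbonate of 16 (6α-OH free)
Conditions: 1,1′-carbonyldiimidazole, DMAP (cat.), PhMe, 80 °C
Reagents that add atoms: 1,1′-carbonyldiimidazole O=C(n1ccnc1)n1ccnc1
Why: The primary C11 and tertiary 8α hydroxyls form a six-membered cyclic carbonate, whereas the cis-diequatorial 6α-hydroxyl cannot bridge and stays free (carbonate protection of a 1,3-diol).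

Step 11
Reactants: 17 cyclic carbonate alcohol
Product: 18 6α,18-epoxy (tetrahydrofuran) carbonate
Conditions: PhI(OAc)2, I2, cyclohexane, hν, 40 °C
Reagents that add atoms: none
Why: In this hypoiodite reaction the 6α-alkoxy radical abstracts hydrogen by 1,5-transfer from the peri 4α-methyl group, the only δ-hydrogen within reach, and iodination/displacement closes the ether, which fixes C4 with the oxidised carbon α and the methyl β.

Step 12
Reactants: 18 6α,18-ether
Product: 19 18,6α-lactone carbonate
Conditions: RuCl3·xH2O (cat.), NaIO4, CCl4/MeCN/H2O, 23 °C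
Reagents that add atoms: sodium periodate [Na+].[O-]I(=O)(=O)=O
Why: RuO4 generated in the flask oxidises the ether methylene C18 to the γ-lactone (ether-to-lactone oxidation).

Step 13
Reactants: 19 lactone carbonate
Product: 21 methyl 6α,8α,11-trihydroxy-4β,8β,10β-trimethyl-trans-decalin-4α-carboxylate (CH2OH at C9β), via potassium carboxylate 20 (not isolated)
Conditions: KOH, MeOH/H2O, 60 °C; evaporate; MeI, KHCO3, DMF, 23 °C
Reagents that add atoms: potassium hydroxide [K+].[OH-]; iodomethane CI
Why: Saponification opens the strained trans-fused lactone and the carbonate, and alkylation of the carboxylate under non-acidic conditions should give the methyl ester without relactonisation.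

Step 14
Reactants: 21 triol methyl ester
Product: 22 C11 iodide of 21
Conditions: I2, PPh3, imidazole, CH2Cl2, 0 °C
Reagents that add atoms: iodine II
Why: The Appel reaction should convert only the primary alcohol, the 6α-hydroxyl being hindered and the 8α-hydroxyl tertiary.

Step 15
Reactants: 23 2,3-dibromopropene; 24 sodium benzenesulfinate
Product: 25 2-bromoallyl phenyl sulfone
Conditions: DMF, 23 °C
Reagents that add atoms: none
Why: SN2 S-alkylation of the sulfinate at the allylic bromide leaves the vinylic bromide untouched.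

Step 16
Reactants: 22 C11 iodide; 25 2-bromoallyl phenyl sulfone
Product: 26 vinyl bromide with C9–CH2–CH2–C(Br)=CH2
Conditions: hexabutylditin, PhH, hν, 80 °C
Reagents that add atoms: none
Why: In this radical allylation the C11 radical adds to the methylene terminus of the allyl sulfone and β-fragmentation of the sulfonyl radical gives the 2-bromoalkene, forming C11–C12 in the presence of free hydroxyls.

Step 17
Reactants: 27 hex-5-en-2-one
Product: 29 (S)-3-hydroxyhex-5-en-2-one, via aminoxy ketone 28 (not isolated)
Conditions: nitrosobenzene, D-proline (cat.), DMSO, 23 °C; then Zn, AcOH, 0 °C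
Reagents that add atoms: nitrosobenzene O=Nc1ccccc1
Why: Proline-catalysed α-aminoxylation through the more substituted enamine should set the future C16 configuration under catalyst control, and zinc cleaves the N–O bond.

Step 18
Reactants: 29 (S)-3-hydroxyhex-5-en-2-one
Product: 30 (S)-5-allyl-4-methylfuran-2(5H)-one
Conditions: (triphenylphosphoranylidene)ketene, PhMe, 110 °C
Reagents that add atoms: (triphenylphosphoranylidene)ketene O=C=C=P(c1ccccc1)(c1ccccc1)c1ccccc1
Why: Addition of the hydroxyl to the ketene and intramolecular Wittig olefination of the methyl ketone give the 4-methylbutenolide without touching the stereocenter.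

Step 19
Reactants: 30 (S)-5-allyl-4-methylfuran-2(5H)-one
Product: 31 (S)-2-(3-methyl-5-oxo-2,5-dihydrofuran-2-yl)acetaldehyde
Conditions: O3, CH2Cl2/MeOH, −78 °C; Me2S
Reagents that add atoms: ozone [O-][O+]=O
Why: Ozonolysis should cleave the electron-rich terminal alkene much faster than the electron-poor butenolide double bond.

Step 20
Reactants: 26 vinyl bromide; 31 butenolide aldehyde
Product: 32 (14R)-allylic alcohol (14-hydroxy precursor of the target)
Conditions: CrCl2, NiCl2 (cat.), chiral 2-(2-methanesulfonamidophenyl)-4-isopropyloxazoline ligand, Et3N, THF, 23 °C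
Reagents that add atoms: none
Why: The Nozaki–Hiyama–Kishi coupling forms C13–C14 chemoselectively at the aldehyde, and the chiral sulfonamide–oxazoline ligand on chromium should control the aldehyde face to give the 14R alcohol.

Step 21
Reactants: 32 (14R)-allylic alcohol
Product: 34 CNP0324515.1 (14S-hydroperoxide), via allylic mesylate 33 (not isolated)
Conditions: MsCl, Et3N, CH2Cl2, −78 °C; then anhydrous H2O2, Et2O, −78 to −40 °C
Reagents that add atoms: hydrogen peroxide OO; methanesulfonyl chloride CS(=O)(=O)Cl (carried only by 33)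
Why: Mesylation of the unhindered allylic C14 hydroxyl and SN2 displacement by hydrogen peroxide at low temperature should give the 14S hydroperoxide with inversion.

Compound list
1 | nitromethane | C[N+](=O)[O-] | starting material
2 | mesityl oxide | CC(=O)C=C(C)C | starting material
3 | 4,4-dimethyl-5-nitropentan-2-one | CC(=O)CC(C)(C)C[N+](=O)[O-] | intermediate
4 | 8-phenylmenthol (one enantiomer; auxiliary stereocenters left unspecified in the SMILES here and in its esters) | CC1CCC(C(C1)O)C(C)(C)c2ccccc2 | starting material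
5 | 2,2,6-trimethyl-4H-1,3-dioxin-4-one | CC1=CC(=O)OC(C)(C)O1 | starting material
6 | 8-phenylmenthyl 3-oxobutanoate | CC1CCC(C(C1)OC(=O)CC(C)=O)C(C)(C)c2ccccc2 | intermediate
7 | 8-phenylmenthyl 2-acetyl-3-oxobutanoate | CC1CCC(C(C1)OC(=O)C(C(C)=O)C(C)=O)C(C)(C)c2ccccc2 | intermediate
8 | 8-phenylmenthyl 2-acetyl-3-(trifluoromethylsulfonyloxy)but-2-enoate | CC1CCC(C(C1)OC(=O)C(C(C)=O)=C(C)OS(=O)(=O)C(F)(F)F)C(C)(C)c2ccccc2 | intermediate
9 | 8-phenylmenthyl 2-acetyl-3-methylpenta-2,4-dienoate | CC1CCC(C(C1)OC(=O)C(C(C)=O)=C(C)C=C)C(C)(C)c2ccccc2 | intermediate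
10 | 8-phenylmenthyl 2-acetyl-3,7,7-trimethyl-6-nitro-9-oxodec-2-enoate | CC1CCC(C(C1)OC(=O)C(C(C)=O)=C(C)CCC([N+](=O)[O-])C(C)(C)CC(C)=O)C(C)(C)c2ccccc2 | intermediate
11 | 8-phenylmenthyl 2-(2-acetyl-1,3,3-trimethyl-4-nitrocyclohexyl)-3-oxobutanoate (C10 as in the target, 5α-H) | CC1CCC(C(C1)OC(=O)C(C(C)=O)[C@@]3(C)CCC([N+](=O)[O-])C(C)(C)[C@@H]3C(C)=O)C(C)(C)c2ccccc2 | intermediate
12 | 8-phenylmenthyl 4,4,8,10β-tetramethyl-3-nitro-6-oxo-trans-decal-7-ene-9β-carboxylate | CC1CCC(C(C1)OC(=O)[C@@H]3[C@@]4(C)CCC([N+](=O)[O-])C(C)(C)[C@@H]4C(=O)C=C3C)C(C)(C)c2ccccc2 | intermediate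
13 | 8α-(pinacolboryl) derivative of 12 (C7 saturated) | CC1CCC(C(C1)OC(=O)[C@@H]3[C@@]4(C)CCC([N+](=O)[O-])C(C)(C)[C@@H]4C(=O)C[C@@]3(C)B5OC(C)(C)C(C)(C)O5)C(C)(C)c2ccccc2 | intermediate
14 | 8-phenylmenthyl 8α-hydroxy-4,4,8β,10β-tetramethyl-3-nitro-6-oxo-trans-decalin-9β-carboxylate | CC1CCC(C(C1)OC(=O)[C@@H]3[C@@]4(C)CCC([N+](=O)[O-])C(C)(C)[C@@H]4C(=O)C[C@@]3(C)O)C(C)(C)c2ccccc2 | intermediate
15 | 8-phenylmenthyl 8α-hydroxy-4,4,8β,10β-tetramethyl-6-oxo-trans-decalin-9β-carboxylate | CC1CCC(C(C1)OC(=O)[C@@H]3[C@@]4(C)CCCC(C)(C)[C@@H]4C(=O)C[C@@]3(C)O)C(C)(C)c2ccccc2 | intermediate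
16 | drimane-6α,8α,11-triol | OC[C@@H]1[C@@]2(C)CCCC(C)(C)[C@@H]2[C@@H](O)C[C@@]1(C)O | intermediate
17 | drimane-6α,8α,11-triol 8,11-carbonate | O=C1OC[C@@H]2[C@@]3(C)CCCC(C)(C)[C@@H]3[C@@H](O)C[C@@]2(C)O1 | intermediate
18 | 6α,18-epoxydrimane-8α,11-diol carbonate | O=C1OC[C@@H]2[C@@]3(C)CCC[C@@](C)(C5)[C@@H]3[C@@H](O5)C[C@@]2(C)O1 | intermediate
19 | 18,6α-lactone of the 8,11-carbonate | O=C1OC[C@@H]2[C@@]3(C)CCC[C@@](C)(C5=O)[C@@H]3[C@@H](O5)C[C@@]2(C)O1 | intermediate
20 | potassium 6α,8α,11-trihydroxy-4β,8β,10β-trimethyl-trans-decalin-4α-carboxylate | OC[C@@H]1[C@@]2(C)CCC[C@@](C)(C(=O)[O-])[C@@H]2[C@@H](O)C[C@@]1(C)O.[K+] | intermediate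
21 | methyl 6α,8α,11-trihydroxy-4β,8β,10β-trimethyl-trans-decalin-4α-carboxylate | OC[C@@H]1[C@@]2(C)CCC[C@@](C)(C(=O)OC)[C@@H]2[C@@H](O)C[C@@]1(C)O | intermediate
22 | C11 iodide of 21 | IC[C@@H]1[C@@]2(C)CCC[C@@](C)(C(=O)OC)[C@@H]2[C@@H](O)C[C@@]1(C)O | intermediate
23 | 2,3-dibromopropene | C=C(Br)CBr | starting material
24 | sodium benzenesulfinate | [Na+].[O-]S(=O)c1ccccc1 | starting material
25 | 2-bromoallyl phenyl sulfone | C=C(Br)CS(=O)(=O)c1ccccc1 | intermediate
26 | methyl 9β-(3-bromobut-3-enyl)-6α,8α-dihydroxy-4β,8β,10β-trimethyl-trans-decalin-4α-carboxylate | C=C(Br)CC[C@@H]1[C@@]2(C)CCC[C@@](C)(C(=O)OC)[C@@H]2[C@@H](O)C[C@@]1(C)O | intermediate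
27 | hex-5-en-2-one | CC(=O)CCC=C | starting material
28 | (S)-3-(phenylaminooxy)hex-5-en-2-one | C=CC[C@@H](C(C)=O)ONc1ccccc1 | intermediate
29 | (S)-3-hydroxyhex-5-en-2-one | C=CC[C@@H](C(C)=O)O | intermediate
30 | (S)-5-allyl-4-methylfuran-2(5H)-one | C=CC[C@@H]1OC(=O)C=C1C | intermediate
31 | (S)-2-(3-methyl-5-oxo-2,5-dihydrofuran-2-yl)acetaldehyde | O=CC[C@@H]1OC(=O)C=C1C | intermediate
32 | (14R,16S)-14-hydroxy analogue of the target | C=C(CC[C@@H]1[C@@]2(C)CCC[C@@](C)(C(=O)OC)[C@@H]2[C@@H](O)C[C@@]1(C)O)[C@@H](C[C@@H]1OC(=O)C=C1C)O | intermediate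
33 | (14R)-methanesulfonate of 32 | C=C(CC[C@@H]1[C@@]2(C)CCC[C@@](C)(C(=O)OC)[C@@H]2[C@@H](O)C[C@@]1(C)O)[C@@H](C[C@@H]1OC(=O)C=C1C)OS(C)(=O)=O | intermediate
34 | CNP0324515.1 | C=C(CC[C@@H]1[C@@]2(C)CCC[C@@](C)(C(=O)OC)[C@@H]2[C@@H](O)C[C@@]1(C)O)[C@H](C[C@@H]1OC(=O)C=C1C)OO | target

Total step count: 21. Longest linear sequence: 16 steps (steps 2–14, 16, 20, 21).

Steps most likely to fail

Step 6. The congested C5–C10 ring closure may not proceed (reversal of the Michael addition), the dienyl ester may oligomerise, or the auxiliary may give poor facial bias. Fallback: the sequence is run stepwise from compounds 3 and 9. Only the DBU stage is carried out and the acyclic nitro diketo ester 10 is isolated. It is converted with TMSOTf/Et3N into the thermodynamic C5=C6 trimethylsilyl enol ether F1. TiCl4 in CH2Cl2 at −78 °C then closes ring A by an intramolecular Mukaiyama–Michael addition to the Lewis-acid-activated alkylidene keto ester, giving 11, which is isolated. A separate aldol condensation (KOtBu, t-BuOH) returns to compound 12.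

Step 11. The 6α-alkoxy radical may undergo β-fragmentation of the C5–C6 bond or abstract hydrogen elsewhere instead of from C18. Fallback: from compound 17 the Barton reaction is used. Nitrosyl chloride in pyridine gives the 6α-nitrite F2. Photolysis in benzene transfers the nitroso group to C18 and, after tautomerisation, gives the 18-oxime F3. Hydrolysis (aqueous NaHSO3, then acid) releases the aldehyde, which closes with the 6α-hydroxyl to the lactol F4. Oxidation (Ag2CO3 on Celite, PhH, 80 °C) gives the lactone, compound 19.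

Step 21. Attack of hydrogen peroxide at the terminal methylene (allylic transposition) or ionisation of the mesylate with loss of configuration may compete with direct SN2 displacement. Fallback: from compound 32 the 2-nitrobenzenesulfonate F5 is prepared (2-nitrobenzenesulfonyl chloride, DMAP, CH2Cl2, 0 °C). It is displaced with the caesium salt of 2-methoxypropan-2-yl hydroperoxide in DMF at 0 °C, a bulkier nucleophile that favours the secondary carbon, to give the peroxyketal F6 with inversion. Mild hydrolysis (AcOH/H2O/THF) releases compound 34.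

Further compounds
F1 | step 6 | trimethylsilyl enol ether (C5=C6) of 10 | CC1CCC(C(C1)OC(=O)C(C(C)=O)=C(C)CCC([N+](=O)[O-])C(C)(C)C=C(C)O[Si](C)(C)C)C(C)(C)c2ccccc2
F2 | step 11 | 6α-nitrite of 17 | O=C1OC[C@@H]2[C@@]3(C)CCCC(C)(C)[C@@H]3[C@@H](ON=O)C[C@@]2(C)O1
F3 | step 11 | 18-oxime of the 6α-hydroxy carbonate | O=C1OC[C@@H]2[C@@]3(C)CCC[C@@](C)(C=NO)[C@@H]3[C@@H](O)C[C@@]2(C)O1
F4 | step 11 | 18,6α-lactol carbonate | O=C1OC[C@@H]2[C@@]3(C)CCC[C@@](C)(C5O)[C@@H]3[C@@H](O5)C[C@@]2(C)O1
F5 | step 21 | (14R)-2-nitrobenzenesulfonate of 32 | C=C(CC[C@@H]1[C@@]2(C)CCC[C@@](C)(C(=O)OC)[C@@H]2[C@@H](O)C[C@@]1(C)O)[C@@H](C[C@@H]1OC(=O)C=C1C)OS(=O)(=O)c1ccccc1[N+](=O)[O-]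
F6 | step 21 | (14S)-2-methoxypropan-2-yl peroxide of the target | C=C(CC[C@@H]1[C@@]2(C)CCC[C@@](C)(C(=O)OC)[C@@H]2[C@@H](O)C[C@@]1(C)O)[C@H](C[C@@H]1OC(=O)C=C1C)OOC(C)(C)OC
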